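In the steps proposed, every chain begun has used one initiator, whatever becomes of it later, so the average chain is monomer in chains divided by initiator used.

- amber: free monomer 0.25 M; transfer agent 11 mM; initiator 25 mM; run made earlier
- flask: free monomer 0.25 M; transfer agent 7.50 mM; initiator 25 mM; time 4.0 h

amber run (percent of the free monomer charged)

| time / min | monomer in chains / % | free monomer / % |
|---|---|---|
| 6.00 | 1.1 | 98.9 |
| 8.00 | 1.5 | 99.0 |
| 12.0 | 2.9 | 98.2 |
| 20.0 | 4.0 | 96.3 |
| 30.0 | 6.6 | 93.1 |
| 50.0 | 11.7 | 87.8 |
| 80.0 | 17.1 | 82.8 |

(each reading ± 0.3 percentage points)

- the average divides the monomer in chains by the number of chains begun, living and dead together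
- steps that have been proposed: free monomer + initiator -> living end + monomer in chains; free monomer + living end -> monomer in chains + living end; living end + transfer agent -> dead chain; 2 living end -> dead end
- the earlier runs do not show the number of chains; that part of a forecast is a guess
- no earlier run changes the charge of transfer agent; that part of a forecast is a guess

- average number of monomer units in a chain (chains begun, living or dead) at 4.0 h
- part of the free monomer that has reacted at 4.0 h

In fractions of the charge, the average is the load times the reacted fraction of free monomer, divided by the used fraction of initiator. The load, 10.0, is free monomer charged per initiator charged, and the amber run has the same value.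

Now draw the curve. The amber run takes up free monomer at 0.132 h⁻¹ of its charge up to 30.0 min, while free monomer stays near 93.1 %. Freeze it there, and the initiator decays as a pseudo-first-order lag. If you read that early uptake as chains beginning, the initiator fraction falls at 10.0 times that rate, a time constant of 0.758 h. This is short-sided, since growth on living ends sits in the same slope.

On this reckoning the initiator fraction crosses 0.5 after 0.525 h. That is the knee of my curve: the chain count still rises after it, ever more slowly, toward the charge of initiator. Because the time constant is well inside 4.0 h, I take 99.5 % of the initiator as used. Continuing the slope gives 41.0 % reacted, which I hold as high, and so an average near 4.12. The changed transfer agent I can only guess at, and I leave it out.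

The forecast says 10 units and 48 % reacted, with “Chains begun cannot exceed 25 mM, and I guess about 12 mM”. My reckoning stands below it on both.

The flask gives 3.71 units and 33.8 % reacted.

    free monomer + initiator → living end + monomer in chains (k = 3.10 M⁻¹ h⁻¹)
    free monomer + living end → monomer in chains + living end, rate k2*[living end]*[free monomer] (k = 23.0 M⁻¹ h⁻¹)
    living end + transfer agent → dead chain (kL = 62.0 M⁻¹ h⁻¹)
    2 living end → dead end (k = 170 M⁻¹ h⁻¹)

At 4.00 h the flask keeps 8.7 % of its initiator against 66 % of its free monomer, and the load with those fractions returns 3.70. The neighbour charged with 0.10 M of initiator has a load of 2.50. It reaches 68.2 % reacted and keeps 19 % of its initiator, so its average is 2.10, and the neighbour stands at 2.12.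

(The runs are simulated from invented constants; the scatter is artificial.)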